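The tricycle is disconnected at C1–C5 and C3–C4 (tricyclo[5.3.1.0^1,5]undecane numbering). This unravels both cyclopentanes to two prenyl groups on a monocyclic, dearomatised acylphloroglucinol whose only ring stereocentre is the methyl/prenyl quaternary carbon (C7). The key step exploits that C1 is the α-carbon of the C10/C11 β-dicarbonyl: one-electron oxidation gives a C1 radical that closes the cyclopentanone ring of the bicyclo[3.2.1]octane, the resulting gem-dimethyl radical (C4) closes the outer cyclopentane at C3, and the last radical takes up oxygen to become the tertiary alcohol. The quaternary carbon is set beforehand by asymmetric dearomative prenylation; the (R)-acyl group comes from (R)-2-methylbutanoic acid.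

Key step: step 5

Assumption: (R)-2-methylbutanoic acid is taken as purchasable in enantiopure form; enolised β-tricarbonyl compounds are drawn as one tautomer, and their descriptors refer to the tautomer drawn.

Step 1
Reactants: 1 (2R)-2-methylbutanoic acid
Product: 2 (2R)-2-methylbutanoyl chloride
Conditions: (COCl)2 (1.1 equiv), DMF (cat.), CH2Cl2, 0 °C to rt; used crude
Reagents that add atoms: oxalyl chloride, ClC(=O)C(=O)Cl
Why: Acid chloride formation through the Vilsmeier-type chloroiminium species runs without base, so no ketene can form and the α-stereocentre should be retained.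

Step 2
Reactants: 2 (2R)-2-methylbutanoyl chloride; 3 2-methylbenzene-1,3,5-triol
Product: 4 (2R)-2-methyl-1-(2,4,6-trihydroxy-3-methylphenyl)butan-1-one
Conditions: AlCl3 (3.5 equiv), PhNO2/CH2Cl2, 0 °C to rt; cold 1 M HCl work-up
Reagents that add atoms: none
Why: Friedel–Crafts acylation should occur at one of the two equivalent free positions of the electron-rich triol, the aluminium-chelated ketone resists a second acylation, and the low temperature is meant to keep the α-stereocentre intact.

Step 3
Reactants: 4 (2R)-2-methyl-1-(2,4,6-trihydroxy-3-methylphenyl)butan-1-one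
Product: 5 (2R)-2-methyl-1-[2,4,6-trihydroxy-3-methyl-5-(3-methylbut-2-en-1-yl)phenyl]butan-1-one
Conditions: prenyl bromide (1.0 equiv), 10% aq. KOH, 0 °C; then dilute HCl
Reagents that add atoms: prenyl bromide (1-bromo-3-methylbut-2-ene), CC(C)=CCBr
Why: Phenolate C-alkylation (C-prenylation) in water, where hydrogen bonding suppresses O-alkylation, should take place at the only unsubstituted ring carbon because only there can the ring re-aromatise, and one equivalent of halide limits over-alkylation.

Step 4
Reactants: 5 (2R)-2-methyl-1-[2,4,6-trihydroxy-3-methyl-5-(3-methylbut-2-en-1-yl)phenyl]butan-1-one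
Product: 6 (6S)-3,5-dihydroxy-6-methyl-4-[(2R)-2-methylbutanoyl]-2,6-bis(3-methylbut-2-en-1-yl)cyclohexa-2,4-dien-1-one
Conditions: Pd2(dba)3·CHCl3 (2.5 mol %), N,N'-(trans-cyclohexane-1,2-diyl)bis[2-(diphenylphosphanyl)benzamide] (7.5 mol %; the enantiomer that gives the 6S dienone), prenyl acetate (1.1 equiv), Et3N (1.1 equiv), THF, 0 °C; dilute HCl work-up
Reagents that add atoms: prenyl acetate (3-methylbut-2-en-1-yl acetate), CC(=O)OCC=C(C)C
Why: In this dearomative Tsuji–Trost asymmetric allylic alkylation the phenolate should attack the CH2 terminus of the π-prenyl complex of divalent palladium through the methyl-bearing ring carbon (less hindered than the prenyl-bearing one, while O-prenyl ethers are re-ionised by zerovalent palladium), and the chiral diphosphine pocket selects the ring face to give the 6S quaternary centre (ligand enantiomer to be chosen in a pilot run).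

Step 5
Reactants: 6 (6S)-3,5-dihydroxy-6-methyl-4-[(2R)-2-methylbutanoyl]-2,6-bis(3-methylbut-2-en-1-yl)cyclohexa-2,4-dien-1-one
Product: 8 (1S,3S,5S,7S)-8-hydroxy-3-(2-hydroxypropan-2-yl)-4,4,7-trimethyl-9-[(2R)-2-methylbutanoyl]tricyclo[5.3.1.0^{1,5}]undec-8-ene-10,11-dione, via tertiary hydroperoxide 7 (not isolated)
Conditions: Mn(OAc)3·2H2O (0.3 equiv), AcOH (0.01 M), slow stream of 2% O2 in N2, rt; then PPh3 (1.5 equiv), rt
Reagents that add atoms: dioxygen, O=O
Why: Trivalent manganese oxidises the enol of 6 to the ring radical at C2 (C1 of 8), which adds 5-exo-trig to the CH carbon of the C6 prenyl group; the tertiary radical so formed (C4 of 8) adds 5-exo-trig to the CH carbon of the second prenyl group and thereby makes the C3–C4 bond, and the final 2-propyl radical is captured by O2, the peroxyl radical being reduced to hydroperoxide 7 by divalent manganese or by a further molecule of 6 before PPh3 removes one oxygen. The closest known reaction types are the Mn(OAc)3-mediated oxidative radical cyclization of prenylated cyclic 1,3-dicarbonyl compounds and the manganese-catalysed aerobic hydroperoxidation of dicarbonyl–alkene radical adducts. Both rings close in the 5-exo-trig mode, first the cyclopentanone ring C1–C5–C6–C7–C11 that completes the bicyclo[3.2.1]octane, then the outer cyclopentane C1–C2–C3–C4–C5. C1 follows from C7 because the short tether can reach the ring radical only on the face that carries it; C5 is set exo (side chain toward the C11 bridge), which avoids the six-membered trione ring and is the only orientation from which a cis-fused second ring can form; C3 is set by the orientation of the dimethylvinyl terminus in the second closure. The step needs the second closure to outrun capture of the C4 radical by O2, which the rigid bicycle (radical and alkene held gauche across C1–C5) and the lean oxygen stream should secure, and it needs the terminus at C3 to lie on the face of the C11 carbonyl; no element of 6 enforces the latter, so the C3 epimer is expected as a co-product that is removed by chromatography.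

Compound list
1 | (2R)-2-methylbutanoic acid | CC[C@@H](C)C(=O)O | starting material
2 | (2R)-2-methylbutanoyl chloride | CC[C@@H](C)C(=O)Cl | intermediate
3 | 2-methylbenzene-1,3,5-triol (2-methylphloroglucinol) | Cc1c(O)cc(O)cc1O | starting material
4 | (2R)-2-methyl-1-(2,4,6-trihydroxy-3-methylphenyl)butan-1-one | CC[C@@H](C)C(=O)c1c(O)cc(O)c(C)c1O | intermediate
5 | (2R)-2-methyl-1-[2,4,6-trihydroxy-3-methyl-5-(3-methylbut-2-en-1-yl)phenyl]butan-1-one | CC[C@@H](C)C(=O)c1c(O)c(CC=C(C)C)c(O)c(C)c1O | intermediate
6 | (6S)-3,5-dihydroxy-6-methyl-4-[(2R)-2-methylbutanoyl]-2,6-bis(3-methylbut-2-en-1-yl)cyclohexa-2,4-dien-1-one | CC[C@@H](C)C(=O)C1=C(O)[C@](C)(CC=C(C)C)C(=O)C(CC=C(C)C)=C1O | intermediate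
7 | (1S,3S,5S,7S)-3-(2-hydroperoxypropan-2-yl)-8-hydroxy-4,4,7-trimethyl-9-[(2R)-2-methylbutanoyl]tricyclo[5.3.1.0^{1,5}]undec-8-ene-10,11-dione | CC[C@@H](C)C(=O)C1=C(O)[C@]2(C)C[C@H]3C(C)(C)[C@@H](C(C)(C)OO)C[C@@]3(C1=O)C2=O | intermediate
8 | (1S,3S,5S,7S)-8-hydroxy-3-(2-hydroxypropan-2-yl)-4,4,7-trimethyl-9-[(2R)-2-methylbutanoyl]tricyclo[5.3.1.0^{1,5}]undec-8-ene-10,11-dione | CC[C@@H](C)C(=O)C1=C(O)[C@]2(C)C[C@H]3C(C)(C)[C@@H](C(C)(C)O)C[C@@]3(C1=O)C2=O | target

Total step count: 5. Longest linear sequence: 5 steps (1 → 2 → 4 → 5 → 6 → 8).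

Steps most likely to fail

Step 5. Oxygen may intercept the ring radical or the C4 radical before the second ring closure, and the second closure has little facial bias at C3. Fallback, setting out from 6: the cascade is run without oxygen (Mn(OAc)3·2H2O, 2.2 equiv, Cu(OAc)2·H2O, 0.5 equiv, degassed AcOH, rt). Divalent copper then oxidises the last radical to the alkene, giving (1S,3R,5S,7S)-8-hydroxy-4,4,7-trimethyl-9-[(2R)-2-methylbutanoyl]-3-(prop-1-en-2-yl)tricyclo[5.3.1.0^{1,5}]undec-8-ene-10,11-dione F1, which is separated from its C3 epimer at this less polar stage. Mukaiyama hydration of the 1,1-disubstituted alkene of F1 (Co(acac)2 cat., PhSiH3, O2, i-PrOH, rt, then PPh3) installs the tertiary alcohol and comes back to the route at 8.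

Step 4. The facial selectivity at the new quaternary carbon may be poor. Attack may also occur at the prenyl-bearing ring carbon or a second time at C2 of the product, and zerovalent palladium may re-ionise the acidic product and erode its configuration. Fallback, setting out from 5: uncatalysed dearomative C-alkylation (prenyl bromide, NaOMe, MeOH, 0 °C) gives 6 together with (6R)-3,5-dihydroxy-6-methyl-4-[(2R)-2-methylbutanoyl]-2,6-bis(3-methylbut-2-en-1-yl)cyclohexa-2,4-dien-1-one F2. These are diastereomers because the side chain is already a single enantiomer. The mixture is taken through step 5 to give 8 and (1R,3R,5R,7R)-8-hydroxy-3-(2-hydroxypropan-2-yl)-4,4,7-trimethyl-9-[(2R)-2-methylbutanoyl]tricyclo[5.3.1.0^{1,5}]undec-8-ene-10,11-dione F3, which are separated by preparative HPLC at the rigid tricyclic stage; the route is rejoined at 8.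

Step 2. The α-stereocentre of the acyl group may partly epimerise under AlCl3, through enolisation of the aluminium-bound aryl ketone or ketene formation from 2. Fallback, setting out from 3 and 2, returning at 4:
- 3 is protected (MOMCl, i-Pr2NEt, CH2Cl2) as 1,3,5-tris(methoxymethoxy)-2-methylbenzene F4.
- 2 is converted (MeNHOMe·HCl, pyridine, CH2Cl2, 0 °C) into (2R)-N-methoxy-N,2-dimethylbutanamide F5.
- Ortho-lithiation of F4 between two acetal oxygens (n-BuLi, THF, 0 °C) and addition to F5 at −78 °C should give, through a chelated tetrahedral intermediate that cannot enolise, (2R)-2-methyl-1-[2,4,6-tris(methoxymethoxy)-3-methylphenyl]butan-1-one F6.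
- HCl in MeOH at rt removes the three acetals and comes back to the route at 4.

Further compounds
F1 | step 5 | (1S,3R,5S,7S)-8-hydroxy-4,4,7-trimethyl-9-[(2R)-2-methylbutanoyl]-3-(prop-1-en-2-yl)tricyclo[5.3.1.0^{1,5}]undec-8-ene-10,11-dione | CC[C@@H](C)C(=O)C1=C(O)[C@]2(C)C[C@H]3C(C)(C)[C@@H](C(C)=C)C[C@@]3(C1=O)C2=O
F2 | step 4 | (6R)-3,5-dihydroxy-6-methyl-4-[(2R)-2-methylbutanoyl]-2,6-bis(3-methylbut-2-en-1-yl)cyclohexa-2,4-dien-1-one | CC[C@@H](C)C(=O)C1=C(O)[C@@](C)(CC=C(C)C)C(=O)C(CC=C(C)C)=C1O
F3 | step 4 | (1R,3R,5R,7R)-8-hydroxy-3-(2-hydroxypropan-2-yl)-4,4,7-trimethyl-9-[(2R)-2-methylbutanoyl]tricyclo[5.3.1.0^{1,5}]undec-8-ene-10,11-dione | CC[C@@H](C)C(=O)C1=C(O)[C@@]2(C)C[C@@H]3C(C)(C)[C@H](C(C)(C)O)C[C@]3(C1=O)C2=O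
F4 | step 2 | 1,3,5-tris(methoxymethoxy)-2-methylbenzene | Cc1c(OCOC)cc(OCOC)cc1OCOC
F5 | step 2 | (2R)-N-methoxy-N,2-dimethylbutanamide | CC[C@@H](C)C(=O)N(C)OC
F6 | step 2 | (2R)-2-methyl-1-[2,4,6-tris(methoxymethoxy)-3-methylphenyl]butan-1-one | CC[C@@H](C)C(=O)c1c(OCOC)cc(OCOC)c(C)c1OCOC
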